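**Retrosynthetic overview**
- The target is reached from its O,O'-dimethyl ether by oxidative demethylation; the prenyl terminus comes from an allyl group by cross-metathesis.
- Key disconnection: the quinonoid ring B is opened at the bond between the side-chain C3'' carbon and the arene, the same bond that closes 3''-oxidised geranylhydroquinone in the biosynthesis. This gives a Z-4-aryl-4-oxo-enal, carried as a 2-aryl-4-alkylfuran (a latent Z-ene-1,4-dicarbonyl).
- The furan ester comes from a 5-aryl-3-furaldehyde by asymmetric allylation, which sets the only stereocentre (S), with acylation in the same flask.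
- The aryl–C1' bond, the counterpart of the aromatic prenylation, is made first, from 3-furaldehyde and 2-bromo-1,4-dimethoxybenzene.
- Ring order: ring A (the dioxygenated benzene ring) is bought; the furan is bought and consumed; ring B is the only ring built (step 3).

Assumption: operations run in one flask without isolating an intermediate count as one step, and the naphthazarin tautomers of the product are treated as one compound.

**Step 1**
Reactants: 1 furan-3-carbaldehyde; 2 2-bromo-1,4-dimethoxybenzene
Product: 7 5-(2,5-dimethoxyphenyl)furan-3-carbaldehyde, via lithium aminoalkoxide 3 (not isolated), via 5-lithiofuryl aminoalkoxide 4 (not isolated), via furylzinc chloride 5 (not isolated), via coupled aminoalkoxide 6 (not isolated)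
Conditions: LiN(CH2CH2)2O (from morpholine, n-BuLi), THF, −78 °C, then 1; sec-BuLi, −78 °C; ZnCl2, −78 → 0 °C; 2, Pd(PPh3)4 (3 mol%), 50 °C; then H2O
Reagents that add atoms: none
Why: In situ protection as the bulky, non-chelating lithium α-amino alkoxide (Comins-type) masks the formyl group and steers sec-BuLi to the remote α-position C5, after which Li-to-Zn transmetalation and Negishi cross-coupling with the aryl bromide form the aryl–furan bond and water releases the aldehyde; no stereocentre is formed.

**Step 2**
Reactants: 7 5-(2,5-dimethoxyphenyl)furan-3-carbaldehyde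
Product: 9 (1S)-1-[5-(2,5-dimethoxyphenyl)furan-3-yl]but-3-en-1-yl 3-methylbutanoate, via stannyl ether 8 (not isolated)
Conditions: allylSnBu3, (S)-BINOL (20 mol%), Ti(OiPr)4 (10 mol%), 4 Å MS, CH2Cl2, −20 °C; then i-BuCOCl, DMAP (10 mol%), −20 °C → rt
Reagents that add atoms: allyltributylstannane C=CC[Sn](CCCC)(CCCC)CCCC; 3-methylbutanoyl chloride (isovaleryl chloride) CC(C)CC(=O)Cl
Why: Keck asymmetric allylation, in which the (S)-BINOL/Ti(OiPr)4 Lewis acid directs the allylstannane to the Si face of the heteroaryl aldehyde and so sets the (S)-carbinol centre as stannyl ether 8, which the acyl chloride esterifies at oxygen (DMAP-catalysed acylation) without touching the C–O bond or the configuration.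

**Step 3**
Reactants: 9 (1S)-1-[5-(2,5-dimethoxyphenyl)furan-3-yl]but-3-en-1-yl 3-methylbutanoate
Product: 13 (1S)-1-(5,8-dimethoxy-1,4-dioxo-1,4-dihydronaphthalen-2-yl)but-3-en-1-yl 3-methylbutanoate, via furan endoperoxide 10 (not isolated), via Z-keto-enal 11 (not isolated), via naphthalene-1,4-diol 12 (not isolated)
Conditions: O2, hν (visible), tetraphenylporphyrin (cat.), CH2Cl2, −78 °C; Me2S, −78 → 0 °C, evaporate; CF3CO2H (5 equiv), chloranil (1.1 equiv), (CF3)2CHOH/CH2Cl2 1:4, 0 °C → rt
Reagents that add atoms: dioxygen O=O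
Why: Proposed new method: singlet oxygen adds [4+2] to the electron-rich 2-arylfuran much faster than it reacts with the monosubstituted alkene, and Me2S reduces endoperoxide 10 to the Z-4-aryl-4-oxo-enal 11, whose cis geometry holds the protonated aldehyde next to the free ortho carbon of the aryl ring (activated by its ortho methoxy group), so a six-membered intramolecular Friedel–Crafts hydroxyalkylation (Bradsher-type closure) followed by enolisation gives naphthalene-1,4-diol 12, which chloranil oxidises at once to quinone 13 before its ortho-hydroxybenzylic ester can ionise; the stereocentre is not involved and the acidic medium avoids deprotonation at the carbon γ to the ketone; the closest known reactions are furan photooxygenation/reduction to Z-ene-1,4-dicarbonyls and acid-mediated aldehyde–arene condensation with quinone oxidation in the same flask, as in Lindsey porphyrin synthesis.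

**Step 4**
Reactants: 13 (1S)-1-(5,8-dimethoxy-1,4-dioxo-1,4-dihydronaphthalen-2-yl)but-3-en-1-yl 3-methylbutanoate
Product: 14 (1S)-1-(5,8-dimethoxy-1,4-dioxo-1,4-dihydronaphthalen-2-yl)-4-methylpent-3-en-1-yl 3-methylbutanoate
Conditions: 2-methyl-2-butene (large excess), second-generation Grubbs catalyst RuCl2(=CHPh)(H2IMes)(PCy3) (5 mol%), CH2Cl2, 35 °C
Reagents that add atoms: 2-methyl-2-butene CC=C(C)C
Why: Olefin cross-metathesis of the terminal alkene with excess 2-methyl-2-butene installs the trisubstituted prenyl terminus with loss of propene, while the electron-poor trisubstituted quinone double bond is inert to the ruthenium carbene and the neutral conditions leave the stereocentre alone.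

**Step 5**
Reactants: 14 (1S)-1-(5,8-dimethoxy-1,4-dioxo-1,4-dihydronaphthalen-2-yl)-4-methylpent-3-en-1-yl 3-methylbutanoate
Product: 16 isovalerylalkannin, (1S)-1-(5,8-dihydroxy-1,4-dioxo-1,4-dihydronaphthalen-2-yl)-4-methylpent-3-en-1-yl 3-methylbutanoate, via naphthodiquinone 15 (not isolated)
Conditions: AgO (4 equiv), 6 M HNO3, acetone, 0 °C, 10 min; extract into CH2Cl2; aq. L-ascorbic acid (1.1 equiv), 0 °C
Reagents that add atoms: water O
Why: AgO oxidative demethylation, in which the dimethoxy ring is oxidised to its radical cation, water adds at the ipso carbons and methanol leaves to give naphthodiquinone 15, which ascorbic acid reduces only as far as the naphthazarin level, so the ester never meets the leuco form and the stereocentre stays untouched under acidic, non-enolising conditions.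

**Compound list**
1 | furan-3-carbaldehyde (3-furaldehyde) | O=Cc1ccoc1 | starting material
2 | 2-bromo-1,4-dimethoxybenzene | COc1ccc(OC)c(Br)c1 | starting material
3 | lithium (furan-3-yl)(morpholin-4-yl)methanolate (racemic at the aminal carbon) | [Li]OC(c1ccoc1)N1CCOCC1 | intermediate
4 | lithium (5-lithiofuran-3-yl)(morpholin-4-yl)methanolate | [Li]OC(c1coc([Li])c1)N1CCOCC1 | intermediate
5 | chloro{4-[(lithiooxy)(morpholin-4-yl)methyl]furan-2-yl}zinc | [Li]OC(c1coc([Zn]Cl)c1)N1CCOCC1 | intermediate
6 | lithium [5-(2,5-dimethoxyphenyl)furan-3-yl](morpholin-4-yl)methanolate | [Li]OC(c1coc(c1)-c1cc(OC)ccc1OC)N1CCOCC1 | intermediate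
7 | 5-(2,5-dimethoxyphenyl)furan-3-carbaldehyde | O=Cc1coc(c1)-c1cc(OC)ccc1OC | intermediate
8 | tributyl{[(1S)-1-[5-(2,5-dimethoxyphenyl)furan-3-yl]but-3-en-1-yl]oxy}stannane | C=CC[C@H](O[Sn](CCCC)(CCCC)CCCC)c1coc(c1)-c1cc(OC)ccc1OC | intermediate
9 | (1S)-1-[5-(2,5-dimethoxyphenyl)furan-3-yl]but-3-en-1-yl 3-methylbutanoate | C=CC[C@H](OC(=O)CC(C)C)c1coc(c1)-c1cc(OC)ccc1OC | intermediate
10 | (1S)-1-[1-(2,5-dimethoxyphenyl)-2,3,7-trioxabicyclo[2.2.1]hept-5-en-5-yl]but-3-en-1-yl 3-methylbutanoate (both bridgehead diastereomers) | C=CC[C@H](OC(=O)CC(C)C)C1=CC2(OOC1O2)c1cc(OC)ccc1OC | intermediate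
11 | (4S,5Z)-7-(2,5-dimethoxyphenyl)-5-formyl-7-oxohepta-1,5-dien-4-yl 3-methylbutanoate | C=CC[C@H](OC(=O)CC(C)C)/C(C=O)=C/C(=O)c1cc(OC)ccc1OC | intermediate
12 | (1S)-1-(1,4-dihydroxy-5,8-dimethoxynaphthalen-2-yl)but-3-en-1-yl 3-methylbutanoate | C=CC[C@H](OC(=O)CC(C)C)c1cc(O)c2c(OC)ccc(OC)c2c1O | intermediate
13 | (1S)-1-(5,8-dimethoxy-1,4-dioxo-1,4-dihydronaphthalen-2-yl)but-3-en-1-yl 3-methylbutanoate | C=CC[C@H](OC(=O)CC(C)C)C1=CC(=O)c2c(OC)ccc(OC)c2C1=O | intermediate
14 | (1S)-1-(5,8-dimethoxy-1,4-dioxo-1,4-dihydronaphthalen-2-yl)-4-methylpent-3-en-1-yl 3-methylbutanoate | CC(C)=CC[C@H](OC(=O)CC(C)C)C1=CC(=O)c2c(OC)ccc(OC)c2C1=O | intermediate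
15 | (1S)-4-methyl-1-(1,4,5,8-tetraoxo-1,4,5,8-tetrahydronaphthalen-2-yl)pent-3-en-1-yl 3-methylbutanoate | CC(C)=CC[C@H](OC(=O)CC(C)C)C1=CC(=O)C2=C(C1=O)C(=O)C=CC2=O | intermediate
16 | isovalerylalkannin, (1S)-1-(5,8-dihydroxy-1,4-dioxo-1,4-dihydronaphthalen-2-yl)-4-methylpent-3-en-1-yl 3-methylbutanoate | CC(C)=CC[C@H](OC(=O)CC(C)C)C1=CC(=O)c2c(O)ccc(O)c2C1=O | target

**Totals**
Total step count: 5. Longest linear sequence: 5 (1 → 7 → 9 → 13 → 14 → 16).

**Steps most likely to fail**

Step 3. The ring that must attack is deactivated by its acyl group; Z-to-E isomerisation of 11 or ionisation of the ester in 12 would also cost material. The fallback gives up the furan-opening closure and builds ring B by aryne cycloaddition. It sets out from 1: Keck allylation as in step 2, but with aqueous work-up, gives (1S)-1-(furan-3-yl)but-3-en-1-ol F2, which isovaleryl chloride and pyridine convert into (1S)-1-(furan-3-yl)but-3-en-1-yl 3-methylbutanoate F3. 3,6-Dimethoxybenzyne F4, generated in the flask from 3,6-dimethoxy-2-(trimethylsilyl)phenyl triflate and CsF in MeCN, adds [4+2] to the furan of F3 to give (1S)-1-(5,8-dimethoxy-1,4-dihydro-1,4-epoxynaphthalen-2-yl)but-3-en-1-yl 3-methylbutanoate F5. Catalytic TsOH in CH2Cl2 isomerises it to (1S)-1-(1-hydroxy-5,8-dimethoxynaphthalen-2-yl)but-3-en-1-yl 3-methylbutanoate F6; its 3-substituted regioisomer, if formed, leads to the same quinone. Oxidation at the free para position with (KSO3)2NO (KH2PO4, acetone/H2O) gives 13, where the route is rejoined.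

Step 5. AgO/HNO3 may attack the electron-rich prenyl alkene, and the diquinone stage is delicate. The fallback removes the methyl groups without an oxidant and before the prenyl group is present. It sets out from 13: BCl3 in CH2Cl2 (−78 → 0 °C) cleaves both peri-methoxy groups through chelation to the quinone carbonyls and gives (1S)-1-(5,8-dihydroxy-1,4-dioxo-1,4-dihydronaphthalen-2-yl)but-3-en-1-yl 3-methylbutanoate F7. Cross-metathesis of F7 with 2-methyl-2-butene (second-generation Hoveyda–Grubbs catalyst, CH2Cl2, 35 °C) then gives the target 16 directly.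

Step 1. The C5 selectivity of the lithiation and the survival of the aminoalkoxide through the Negishi coupling are the weak points. The fallback reverses the polarity of the coupling and avoids lithiation. It sets out from 1: electrophilic bromination (Br2, AlCl3, CH2Cl2, 0 °C) goes to C5, the α-position not conjugated to the formyl group, and gives 5-bromofuran-3-carbaldehyde F1. Suzuki–Miyaura coupling of F1 with commercial (2,5-dimethoxyphenyl)boronic acid (PdCl2(dppf), K2CO3, dioxane/H2O, 80 °C) gives 7, where the route is rejoined.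

**Further compounds**
F1 | step 1 | 5-bromofuran-3-carbaldehyde | O=Cc1coc(Br)c1
F2 | step 3 | (1S)-1-(furan-3-yl)but-3-en-1-ol | C=CC[C@H](O)c1ccoc1
F3 | step 3 | (1S)-1-(furan-3-yl)but-3-en-1-yl 3-methylbutanoate | C=CC[C@H](OC(=O)CC(C)C)c1ccoc1
F4 | step 3 | 3,6-dimethoxybenzyne | COC1=CC=C(OC)C#C1
F5 | step 3 | (1S)-1-(5,8-dimethoxy-1,4-dihydro-1,4-epoxynaphthalen-2-yl)but-3-en-1-yl 3-methylbutanoate (both bridgehead diastereomers) | C=CC[C@H](OC(=O)CC(C)C)C1=CC2OC1c1c(OC)ccc(OC)c12
F6 | step 3 | (1S)-1-(1-hydroxy-5,8-dimethoxynaphthalen-2-yl)but-3-en-1-yl 3-methylbutanoate | C=CC[C@H](OC(=O)CC(C)C)c1ccc2c(OC)ccc(OC)c2c1O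
F7 | step 5 | (1S)-1-(5,8-dihydroxy-1,4-dioxo-1,4-dihydronaphthalen-2-yl)but-3-en-1-yl 3-methylbutanoate | C=CC[C@H](OC(=O)CC(C)C)C1=CC(=O)c2c(O)ccc(O)c2C1=O
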